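**Retrosynthetic overview** (disconnections listed from the starting materials upward)
1. Key C–C disconnection: the indole C2–C3 bond, made by crossed Claisen condensation of nitrotoluene 1 with diethyl oxalate 2 (enolate 3).
2. Rings: the benzene ring is bought in 1; the pyrrole ring is closed second, by reduction of 3 (through 4 and 5) to indole ester 6; the C2 carboxyl is then removed (7, 8) to give 6-bromoindole 9.
3. Polyamine: C–N disconnections lead back to N-Boc-putrescine 10 and acrylonitrile 11 (12, 13, then N1-free di-Boc-spermidine 14).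
4. C3–glyoxyl bond: 9 + oxalyl chloride 15 (acid chloride 16); amide C–N bond: 16 + 14 (17).
5. End: Boc removal (salt 18) and liberation of the free base 19.

Assumption: the target has no stereocentre and no stereogenic double bond, so it is made as the achiral free base and no stereocontrol is needed.

**Route**

Step 1
Reactants: 1 4-bromo-2-nitrotoluene; 2 diethyl oxalate
Product: 3 potassium (Z)-1-(4-bromo-2-nitrophenyl)-3-ethoxy-3-oxoprop-1-en-2-olate (potassium enolate of ethyl (4-bromo-2-nitrophenyl)pyruvate)
Conditions: KOEt (1.1 equiv), (CO2Et)2 (1.2 equiv), dry Et2O/EtOH, 0 °C → rt, 24 h; filter the red salt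
Reagents that add atoms: potassium ethoxide, CC[O-].[K+]
Why: The ortho-nitro group makes the methyl protons acidic enough for ethoxide, and the benzylic carbanion acylates non-enolisable diethyl oxalate in a crossed Claisen condensation (first stage of the Reissert indole synthesis) that is driven by precipitation of the stabilised enolate salt; no stereocentre is formed.

Step 2
Reactants: 3 potassium enolate of ethyl (4-bromo-2-nitrophenyl)pyruvate
Product: 6 ethyl 6-bromo-1H-indole-2-carboxylate, via nitroarylpyruvate ester 4 (not isolated), via aminoarylpyruvate ester 5 (not isolated)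
Conditions: Fe powder (5 equiv), AcOH/EtOH (1:1), 80 °C, 2 h
Reagents that add atoms: none
Why: AcOH liberates keto ester 4, Fe/AcOH reduces the nitro group without touching the aryl C–Br bond, and aniline 5 condenses with the neighbouring ketone and dehydrates to the aromatic indole (Reissert reductive cyclisation).

Step 3
Reactants: 6 ethyl 6-bromo-1H-indole-2-carboxylate
Product: 8 6-bromo-1H-indole-2-carboxylic acid, via sodium carboxylate 7 (not isolated)
Conditions: NaOH (3 equiv), EtOH/H2O, reflux, 2 h; then 2 M HCl to pH 2, filter
Reagents that add atoms: sodium hydroxide, [Na+].[OH-]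
Why: Plain ester saponification; the indole and the aryl bromide are inert to aqueous hydroxide, and the acid precipitates on acidification.

Step 4
Reactants: 8 6-bromo-1H-indole-2-carboxylic acid
Product: 9 6-bromo-1H-indole
Conditions: Cu powder (10 mol %), quinoline, 220 °C, N2, 1.5 h; dilute HCl wash
Reagents that add atoms: none
Why: Indole-2-carboxylic acids lose CO2 on heating in quinoline (copper-assisted protodecarboxylation), and with only catalytic Cu and no added base or ligand the aryl C–Br bond is left alone.

Step 5
Reactants: 10 tert-butyl (4-aminobutyl)carbamate; 11 acrylonitrile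
Product: 12 tert-butyl (4-((2-cyanoethyl)amino)butyl)carbamate
Conditions: acrylonitrile (1.05 equiv), MeOH, 0 °C → rt, 16 h
Reagents that add atoms: none
Why: Aza-Michael addition of the primary amine to acrylonitrile stops cleanly at mono-cyanoethylation with one equivalent of acceptor, because the second addition is much slower.

Step 6
Reactants: 12 tert-butyl (4-((2-cyanoethyl)amino)butyl)carbamate
Product: 13 tert-butyl (4-((tert-butoxycarbonyl)amino)butyl)(2-cyanoethyl)carbamate
Conditions: Boc2O (1.1 equiv), Et3N, CH2Cl2, rt, 12 h
Reagents that add atoms: di-tert-butyl dicarbonate, CC(C)(C)OC(=O)OC(=O)OC(C)(C)C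
Why: Carbamoylation of the only basic nitrogen blocks the future central amine, so that the nitrile-derived nitrogen will be the only free amine in the coupling.

Step 7
Reactants: 13 tert-butyl (4-((tert-butoxycarbonyl)amino)butyl)(2-cyanoethyl)carbamate
Product: 14 tert-butyl (3-aminopropyl)(4-((tert-butoxycarbonyl)amino)butyl)carbamate
Conditions: H2 (4 bar), Raney Ni, 7 M NH3 in MeOH, rt, 16 h
Reagents that add atoms: none
Why: Catalytic hydrogenation of the nitrile gives the primary amine, excess NH3 suppresses secondary-amine formation, and Boc carbamates are inert to these conditions.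

Step 8
Reactants: 9 6-bromo-1H-indole; 15 oxalyl chloride
Product: 16 2-(6-bromo-1H-indol-3-yl)-2-oxoacetyl chloride
Conditions: (COCl)2 (1.3 equiv), dry Et2O, 0 °C → rt, 3 h; filter the yellow solid under N2, use at once
Reagents that add atoms: none
Why: The enamine-like C3 of the N–H indole is acylated by oxalyl chloride without a Lewis acid (Friedel–Crafts-type acylation, Speeter–Anthony procedure), and the deactivated product precipitates, so it reacts only once.

Step 9
Reactants: 16 2-(6-bromo-1H-indol-3-yl)-2-oxoacetyl chloride; 14 tert-butyl (3-aminopropyl)(4-((tert-butoxycarbonyl)amino)butyl)carbamate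
Product: 17 tert-butyl (3-(2-(6-bromo-1H-indol-3-yl)-2-oxoacetamido)propyl)(4-((tert-butoxycarbonyl)amino)butyl)carbamate
Conditions: Et3N (2.5 equiv), dry THF, 0 °C → rt, 12 h
Reagents that add atoms: none
Why: N-acylation of the single free primary amine by the acid chloride is far faster than attack on the vinylogous-amide ketone or on the indole N–H, and Et3N takes up the HCl so the Boc groups survive.

Step 10
Reactants: 17 di-Boc glyoxamide
Product: 18 didemnidine B bis(trifluoroacetate)
Conditions: TFA/CH2Cl2 (1:4), rt, 2 h; evaporate; C18 chromatography (H2O/MeOH, 0.05 % TFA)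
Reagents that add atoms: trifluoroacetic acid, OC(=O)C(F)(F)F
Why: Acidolysis removes both Boc groups as 2-methylpropene and CO2, while the α-ketoamide, the electron-poor 3-acylindole and the aryl bromide are stable to TFA.

Step 11
Reactants: 18 didemnidine B bis(trifluoroacetate)
Product: 19 didemnidine B (free base)
Conditions: 2 M NH3 in MeOH (large excess), rt; evaporate; NH2-silica chromatography (CH2Cl2/MeOH); store cold under Ar
Reagents that add atoms: none
Why: Simple acid–base liberation of the di-ammonium salt by excess volatile ammonia, with the amine-functionalised silica keeping the triamine as the free base and holding back the trifluoroacetate.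

**Compound list**
1 | 4-bromo-2-nitrotoluene (4-bromo-1-methyl-2-nitrobenzene) | Cc1ccc(Br)cc1[N+](=O)[O-] | starting material
2 | diethyl oxalate | CCOC(=O)C(=O)OCC | starting material
3 | potassium (Z)-1-(4-bromo-2-nitrophenyl)-3-ethoxy-3-oxoprop-1-en-2-olate | CCOC(=O)/C([O-])=C/c1ccc(Br)cc1[N+](=O)[O-].[K+] | intermediate
4 | ethyl 3-(4-bromo-2-nitrophenyl)-2-oxopropanoate | CCOC(=O)C(=O)Cc1ccc(Br)cc1[N+](=O)[O-] | intermediate
5 | ethyl 3-(2-amino-4-bromophenyl)-2-oxopropanoate | CCOC(=O)C(=O)Cc1ccc(Br)cc1N | intermediate
6 | ethyl 6-bromo-1H-indole-2-carboxylate | CCOC(=O)c1cc2ccc(Br)cc2[nH]1 | intermediate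
7 | sodium 6-bromo-1H-indole-2-carboxylate | [Na+].[O-]C(=O)c1cc2ccc(Br)cc2[nH]1 | intermediate
8 | 6-bromo-1H-indole-2-carboxylic acid | OC(=O)c1cc2ccc(Br)cc2[nH]1 | intermediate
9 | 6-bromo-1H-indole | Brc1ccc2cc[nH]c2c1 | intermediate
10 | tert-butyl (4-aminobutyl)carbamate (N-Boc-putrescine) | CC(C)(C)OC(=O)NCCCCN | starting material
11 | acrylonitrile | C=CC#N | starting material
12 | tert-butyl (4-((2-cyanoethyl)amino)butyl)carbamate | CC(C)(C)OC(=O)NCCCCNCCC#N | intermediate
13 | tert-butyl (4-((tert-butoxycarbonyl)amino)butyl)(2-cyanoethyl)carbamate | CC(C)(C)OC(=O)NCCCCN(CCC#N)C(=O)OC(C)(C)C | intermediate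
14 | tert-butyl (3-aminopropyl)(4-((tert-butoxycarbonyl)amino)butyl)carbamate | CC(C)(C)OC(=O)NCCCCN(CCCN)C(=O)OC(C)(C)C | intermediate
15 | oxalyl chloride | ClC(=O)C(=O)Cl | starting material
16 | 2-(6-bromo-1H-indol-3-yl)-2-oxoacetyl chloride | ClC(=O)C(=O)c1c[nH]c2cc(Br)ccc12 | intermediate
17 | tert-butyl (3-(2-(6-bromo-1H-indol-3-yl)-2-oxoacetamido)propyl)(4-((tert-butoxycarbonyl)amino)butyl)carbamate | CC(C)(C)OC(=O)NCCCCN(CCCNC(=O)C(=O)c1c[nH]c2cc(Br)ccc12)C(=O)OC(C)(C)C | intermediate
18 | didemnidine B bis(trifluoroacetate) | [NH3+]CCCC[NH2+]CCCNC(=O)C(=O)c1c[nH]c2cc(Br)ccc12.[O-]C(=O)C(F)(F)F.[O-]C(=O)C(F)(F)F | intermediate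
19 | didemnidine B, N-(3-((4-aminobutyl)amino)propyl)-2-(6-bromo-1H-indol-3-yl)-2-oxoacetamide | NCCCCNCCCNC(=O)C(=O)c1c[nH]c2cc(Br)ccc12 | target

**Step count**
Total: 11 steps. Longest linear sequence: 8 steps (steps 1, 2, 3, 4, 8, 9, 10, 11 from 1). The amine branch (steps 5, 6, 7) joins at step 9.

**Three steps most likely to fail, each with a fallback**

Step 1 (Claisen condensation). It needs strictly dry alkoxide, the equilibrium is only pulled over by precipitation of 3, and nitrotoluene anions can dimerise oxidatively. The fallback sets out from 1. The same benzylic carbanion is condensed with N,N-dimethylformamide dimethyl acetal (COC(OC)N(C)C; DMF, 110 °C) to give (E)-2-(4-bromo-2-nitrophenyl)-N,N-dimethylethen-1-amine F1. Reduction of F1 with Fe powder in AcOH/EtOH at 80 °C gives the aniline, which displaces dimethylamine and closes the pyrrole ring (Batcho–Leimgruber indole synthesis). The fallback comes back to the route at 9, so steps 2 to 4 are not needed.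

Step 4 (decarboxylation). At 220 °C the reaction may stall, tar, or lose some bromine. The fallback sets out from 3, which is acidified (1 M HCl, EtOAc) so that keto ester 4 is isolated. The activated benzylic CH2 of 4 is condensed with N,N-dimethylformamide dimethyl acetal (toluene, 60 °C) to give ethyl (E)-3-(4-bromo-2-nitrophenyl)-4-(dimethylamino)-2-oxobut-3-enoate F2. Fe powder in AcOH then reduces the nitro group, and the aniline displaces dimethylamine from the enaminone carbon, which is more reactive than the now vinylogous-amide ketone. This gives ethyl 2-(6-bromo-1H-indol-3-yl)-2-oxoacetate F3, in which the Claisen-made bond is the indole–glyoxyl bond and no carboxyl has to be removed. Heating F3 with amine 14 in EtOH at 60 °C gives the amide. The fallback comes back to the route at 17, so steps 8 and 9 are not needed. This sequence is less precedented than the main route: the enol of 4 may be O-methylated, and the aniline may attack the ketone instead.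

Step 7 (nitrile hydrogenation). Secondary-amine dimers, catalyst poisoning or an incomplete reaction are possible. The fallback sets out from 10 and uses no reduction. N-Alkylation with N-(3-bromopropyl)phthalimide (BrCCCN1C(=O)c2ccccc2C1=O; K2CO3, MeCN, 60 °C) gives tert-butyl (4-((3-(1,3-dioxoisoindolin-2-yl)propyl)amino)butyl)carbamate F4. Boc2O in CH2Cl2 converts it to tert-butyl (4-((tert-butoxycarbonyl)amino)butyl)(3-(1,3-dioxoisoindolin-2-yl)propyl)carbamate F5. Hydrazinolysis of the phthalimide (N2H4·H2O, EtOH, reflux; Gabriel-type release) then frees the primary amine, and the fallback comes back to the route at 14.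

**Further compounds**
F1 | step 1 | (E)-2-(4-bromo-2-nitrophenyl)-N,N-dimethylethen-1-amine | CN(C)/C=C/c1ccc(Br)cc1[N+](=O)[O-]
F2 | step 4 | ethyl (E)-3-(4-bromo-2-nitrophenyl)-4-(dimethylamino)-2-oxobut-3-enoate | CCOC(=O)C(=O)/C(=C/N(C)C)c1ccc(Br)cc1[N+](=O)[O-]
F3 | step 4 | ethyl 2-(6-bromo-1H-indol-3-yl)-2-oxoacetate | CCOC(=O)C(=O)c1c[nH]c2cc(Br)ccc12
F4 | step 7 | tert-butyl (4-((3-(1,3-dioxoisoindolin-2-yl)propyl)amino)butyl)carbamate | CC(C)(C)OC(=O)NCCCCNCCCN1C(=O)c2ccccc2C1=O
F5 | step 7 | tert-butyl (4-((tert-butoxycarbonyl)amino)butyl)(3-(1,3-dioxoisoindolin-2-yl)propyl)carbamate | CC(C)(C)OC(=O)NCCCCN(CCCN1C(=O)c2ccccc2C1=O)C(=O)OC(C)(C)C
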